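**Retrosynthetic overview**

The target is the (3R)-isoflavan; the last step frees O7–H from a tosylate, and the pyran ring (ring C) is the only ring made in the route and is closed last, by forming the C3–C4 bond (rings A and B are bought as arenes).
C3–C4 disconnection: C4 goes back to the formyl carbon of a ring A salicylaldehyde ether, used as its N–H hydrazone (a traceless benzylic carbanion equivalent that leaves as N2), and C3 goes back to a ring B benzylic carbinol that ionises to a para-quinone methide.
Enabling feature: O4'–H of ring B is para to C1', the ring carbon that bears C3, so C3 can become the exocyclic electrophilic terminus of a para-quinone methide; C4 sits on C4a of ring A between C5–OMe and C8a–O1, so it is the formyl carbon of a 2,6-dioxygenated benzaldehyde whose phenol oxygen O1 already carries C2.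
The two halves are joined through the O1–C2 ether bond: the ring A phenol aldehyde opens a ring B styrene oxide formed in situ from a bromohydrin (from 1-(4-hydroxy-2-methoxyphenyl)ethanone by pivaloylation, α-bromination and reduction).
Ring A comes from 2,4-dihydroxy-6-methoxybenzaldehyde: tosylation of the para hydroxyl, prenylation of the chelated hydroxyl, then two consecutive [3,3] shifts (Claisen, Cope) place the prenyl group on the carbon between OMe and OTs (future C6) and free the phenol that becomes O1.

Key step: step 9

Remark: the sense of induction of the phosphoric acid in step 9 cannot be derived from precedent; TRIP is to be used as the enantiomer that delivers the drawn configuration in a test reaction.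

**Route**

Step 1
Reactants: 1 2,4-dihydroxy-6-methoxybenzaldehyde
Product: 2 4-formyl-3-hydroxy-5-methoxyphenyl 4-methylbenzenesulfonate
Conditions: TsCl (1.05 equiv), K2CO3 (1.2 equiv), acetone, 0 °C → rt
Reagents that add atoms: p-toluenesulfonyl chloride, Cc1ccc(cc1)S(=O)(=O)Cl
Why: Selective O-sulfonylation, because the hydroxyl para to the formyl group is the more acidic, non-chelated phenol while the ortho hydroxyl is held in a hydrogen bond to the carbonyl, so one equivalent of TsCl should react at the para oxygen only.

Step 2
Reactants: 2 4-formyl-3-hydroxy-5-methoxyphenyl 4-methylbenzenesulfonate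
Product: 3 4-formyl-3-methoxy-5-[(3-methylbut-2-en-1-yl)oxy]phenyl 4-methylbenzenesulfonate
Conditions: prenyl bromide (1.5 equiv), K2CO3 (2 equiv), DMF, 40 °C
Reagents that add atoms: prenyl bromide (1-bromo-3-methylbut-2-ene), CC(C)=CCBr
Why: Williamson ether synthesis on the remaining chelated phenol in a dipolar aprotic solvent, to which the aryl tosylate and the aldehyde are inert.

Step 3
Reactants: 3 4-formyl-3-methoxy-5-[(3-methylbut-2-en-1-yl)oxy]phenyl 4-methylbenzenesulfonate
Product: 6 4-formyl-5-hydroxy-3-methoxy-2-(3-methylbut-2-en-1-yl)phenyl 4-methylbenzenesulfonate, via ortho-dienone 4 (not isolated), via para-dienone 5 (not isolated)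
Conditions: N,N-diethylaniline, 195 °C, Ar, sealed tube
Reagents that add atoms: none
Why: Aromatic Claisen rearrangement followed by Cope rearrangement (para-Claisen), in which the first [3,3] shift can only go to the free ortho carbon and the crowded 1,1-dimethylallyl group of dienone 4 should undergo a second [3,3] shift to the para carbon between the methoxy and tosyloxy groups before enolisation, so the prenyl group arrives unrearranged and the phenol that becomes O1 is set free.

Step 4
Reactants: 7 1-(4-hydroxy-2-methoxyphenyl)ethan-1-one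
Product: 8 4-acetyl-3-methoxyphenyl 2,2-dimethylpropanoate
Conditions: pivaloyl chloride (1.2 equiv), K2CO3 (1.5 equiv), acetone, 0 °C → rt
Reagents that add atoms: pivaloyl chloride, CC(C)(C)C(=O)Cl
Why: Standard O-acylation of a phenol; the pivalate lowers the reactivity of ring B towards ring bromination in step 5 and is later removed by hydrazine.

Step 5
Reactants: 8 4-acetyl-3-methoxyphenyl 2,2-dimethylpropanoate
Product: 9 4-(bromoacetyl)-3-methoxyphenyl 2,2-dimethylpropanoate
Conditions: CuBr2 (2.1 equiv), EtOAc–CHCl3 (1:1), reflux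
Reagents that add atoms: CuBr2, Br[Cu]Br
Why: Heterogeneous α-bromination of an aryl methyl ketone with CuBr2, which proceeds through the enol and should stop at the monobromide without touching the acyloxy-deactivated ring.

Step 6
Reactants: 9 4-(bromoacetyl)-3-methoxyphenyl 2,2-dimethylpropanoate
Product: 10 4-(2-bromo-1-hydroxyethyl)-3-methoxyphenyl 2,2-dimethylpropanoate (racemic)
Conditions: NaBH4 (0.6 equiv), MeOH–THF, −10 °C
Reagents that add atoms: none
Why: Fast borohydride reduction of the activated α-bromo ketone at low temperature should leave the aryl pivalate and the C–Br bond intact; the carbinol is racemic, which does not matter because this carbon is planarised in the quinone methide of step 9.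

Step 7
Reactants: 6 4-formyl-5-hydroxy-3-methoxy-2-(3-methylbut-2-en-1-yl)phenyl 4-methylbenzenesulfonate; 10 4-(2-bromo-1-hydroxyethyl)-3-methoxyphenyl 2,2-dimethylpropanoate (racemic)
Product: 12 4-{2-[2-formyl-3-methoxy-4-(3-methylbut-2-en-1-yl)-5-(tosyloxy)phenoxy]-1-hydroxyethyl}-3-methoxyphenyl 2,2-dimethylpropanoate (racemic), via epoxide 11 (not isolated)
Conditions: K2CO3 (2.5 equiv), DMF, 65 °C
Reagents that add atoms: none
Why: The base closes the bromohydrin to styrene oxide 11, which the phenoxide of 6 should open by SN2 attack at the unhindered CH2 terminus (epoxide-opening etherification), forming the O1–C2 bond and leaving the secondary benzylic alcohol, with the ortho-methoxy group disfavouring attack at the benzylic carbon.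

Step 8
Reactants: 12 4-{2-[2-formyl-3-methoxy-4-(3-methylbut-2-en-1-yl)-5-(tosyloxy)phenoxy]-1-hydroxyethyl}-3-methoxyphenyl 2,2-dimethylpropanoate (racemic)
Product: 13 4-[(E)-hydrazinylidenemethyl]-5-[2-hydroxy-2-(4-hydroxy-2-methoxyphenyl)ethoxy]-3-methoxy-2-(3-methylbut-2-en-1-yl)phenyl 4-methylbenzenesulfonate (racemic)
Conditions: N2H4·H2O (10 equiv), degassed EtOH–THF, Ar, 0 °C → 40 °C
Reagents that add atoms: hydrazine monohydrate, NN.O
Why: Hydrazone formation with a large excess of hydrazine (which suppresses azine formation) together with hydrazinolysis of the aryl pivalate, so one reagent should unmask both the C4 nucleophile and the 4'-hydroxyl trigger while the aryl tosylate, the prenyl group and the benzylic alcohol stay untouched.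

Step 9
Reactants: 13 4-[(E)-hydrazinylidenemethyl]-5-[2-hydroxy-2-(4-hydroxy-2-methoxyphenyl)ethoxy]-3-methoxy-2-(3-methylbut-2-en-1-yl)phenyl 4-methylbenzenesulfonate (racemic)
Product: 16 (3R)-3-(4-hydroxy-2-methoxyphenyl)-5-methoxy-6-(3-methylbut-2-en-1-yl)-3,4-dihydro-2H-chromen-7-yl 4-methylbenzenesulfonate, via para-quinone methide 14 (not isolated), via diazene 15 (not isolated)
Conditions: TRIP [3,3'-bis(2,4,6-triisopropylphenyl)-1,1'-binaphthyl-2,2'-diyl hydrogen phosphate] (10 mol%, enantiomer that gives the (3R) product 16), 5 Å MS, toluene, 0.005 M (13 added over 6 h), −20 °C → 25 °C, Ar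
Reagents that add atoms: none
Why: Proposed new method: the chiral phosphoric acid should dehydrate the 4-hydroxybenzylic alcohol of 13 to the ring B para-quinone methide 14, whose exocyclic carbon (future C3) is attacked by the azomethine carbon of the tethered N–H hydrazone (future C4, an aza-enamine carbon nucleophile) to give diazene 15, which loses N2 with C–H formation, so the former formyl carbon ends as the C4 methylene without any reductant. The closest known reaction types are phosphoric-acid-catalysed enantioselective 1,6-additions of N–H- or O–H-bearing carbon nucleophiles to para-quinone methides generated in situ from 4-hydroxybenzyl alcohols, and the use of aldehyde N–H hydrazones as alkyl carbanion equivalents that expel N2 after C–C bond formation (the last stage of a Wolff–Kishner reduction); their combination in a ring closure is untested. Ring C closes by C3–C4 bond formation in a 6-exo-trig mode with respect to the exocyclic C3=C1' double bond, driven by re-aromatisation of ring B and by irreversible loss of N2. C3, the only stereocentre, is set in this bond formation under catalyst control: the phosphate is hydrogen-bonded to the quinone methide oxygen and to the hydrazone N–H and leaves one face of C3 open, while C4 becomes a CH2 group. The step needs carbon rather than nitrogen attack of the hydrazone, and C4 rather than the free ring A carbon C8 as the nucleophile; the tether secures the first (nitrogen attack would need an eight-membered ring and is reversible), and the tosylate on O7, the C=N acceptor on C4a and the strain of the five-membered alternative secure the second.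

Step 10
Reactants: 16 (3R)-3-(4-hydroxy-2-methoxyphenyl)-5-methoxy-6-(3-methylbut-2-en-1-yl)-3,4-dihydro-2H-chromen-7-yl 4-methylbenzenesulfonate
Product: 17 (3R)-3-(4-hydroxy-2-methoxyphenyl)-5-methoxy-6-(3-methylbut-2-en-1-yl)-3,4-dihydro-2H-chromen-7-ol
Conditions: KOH (6 equiv), MeOH–H2O (4:1), 65 °C, Ar; then aq. NH4Cl
Reagents that add atoms: none
Why: Cleavage of the aryl sulfonate by hydroxide attack at sulfur; the isoflavan has no base-labile stereocentre (C3–H is not acidic) and the prenyl group is stable to alkali, so the ortho-prenyl phenol is liberated without ever meeting acid.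

**Compound list**

1 | 2,4-dihydroxy-6-methoxybenzaldehyde | COc1cc(O)cc(O)c1C=O | starting material
2 | 4-formyl-3-hydroxy-5-methoxyphenyl 4-methylbenzenesulfonate | COc1cc(OS(=O)(=O)c2ccc(C)cc2)cc(O)c1C=O | intermediate
3 | 4-formyl-3-methoxy-5-[(3-methylbut-2-en-1-yl)oxy]phenyl 4-methylbenzenesulfonate | COc1cc(OS(=O)(=O)c2ccc(C)cc2)cc(OCC=C(C)C)c1C=O | intermediate
4 | ortho-dienone: 4-formyl-3-methoxy-6-(2-methylbut-3-en-2-yl)-5-oxocyclohexa-1,3-dien-1-yl 4-methylbenzenesulfonate (racemic, formed in situ) | COC1=C(C=O)C(=O)C(C(C)(C)C=C)C(OS(=O)(=O)c2ccc(C)cc2)=C1 | intermediate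
5 | para-dienone: 4-formyl-5-methoxy-6-(3-methylbut-2-en-1-yl)-3-oxocyclohexa-1,4-dien-1-yl 4-methylbenzenesulfonate (racemic, formed in situ) | COC1=C(C=O)C(=O)C=C(OS(=O)(=O)c2ccc(C)cc2)C1CC=C(C)C | intermediate
6 | 4-formyl-5-hydroxy-3-methoxy-2-(3-methylbut-2-en-1-yl)phenyl 4-methylbenzenesulfonate | COc1c(CC=C(C)C)c(OS(=O)(=O)c2ccc(C)cc2)cc(O)c1C=O | intermediate
7 | 1-(4-hydroxy-2-methoxyphenyl)ethan-1-one | COc1cc(O)ccc1C(C)=O | starting material
8 | 4-acetyl-3-methoxyphenyl 2,2-dimethylpropanoate | COc1cc(OC(=O)C(C)(C)C)ccc1C(C)=O | intermediate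
9 | 4-(bromoacetyl)-3-methoxyphenyl 2,2-dimethylpropanoate | COc1cc(OC(=O)C(C)(C)C)ccc1C(=O)CBr | intermediate
10 | 4-(2-bromo-1-hydroxyethyl)-3-methoxyphenyl 2,2-dimethylpropanoate (racemic) | COc1cc(OC(=O)C(C)(C)C)ccc1C(O)CBr | intermediate
11 | 3-methoxy-4-(oxiran-2-yl)phenyl 2,2-dimethylpropanoate (racemic, formed in situ) | COc1cc(OC(=O)C(C)(C)C)ccc1C1CO1 | intermediate
12 | 4-{2-[2-formyl-3-methoxy-4-(3-methylbut-2-en-1-yl)-5-(tosyloxy)phenoxy]-1-hydroxyethyl}-3-methoxyphenyl 2,2-dimethylpropanoate (racemic) | COc1cc(OC(=O)C(C)(C)C)ccc1C(O)COc1cc(OS(=O)(=O)c2ccc(C)cc2)c(CC=C(C)C)c(OC)c1C=O | intermediate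
13 | 4-[(E)-hydrazinylidenemethyl]-5-[2-hydroxy-2-(4-hydroxy-2-methoxyphenyl)ethoxy]-3-methoxy-2-(3-methylbut-2-en-1-yl)phenyl 4-methylbenzenesulfonate (racemic) | COc1cc(O)ccc1C(O)COc1cc(OS(=O)(=O)c2ccc(C)cc2)c(CC=C(C)C)c(OC)c1/C=N/N | intermediate
14 | ring B para-quinone methide: 4-[(E)-hydrazinylidenemethyl]-3-methoxy-5-[2-(2-methoxy-4-oxocyclohexa-2,5-dien-1-ylidene)ethoxy]-2-(3-methylbut-2-en-1-yl)phenyl 4-methylbenzenesulfonate (formed in situ) | COC1=CC(=O)C=CC1=CCOc1cc(OS(=O)(=O)c2ccc(C)cc2)c(CC=C(C)C)c(OC)c1/C=N/N | intermediate
15 | 4-diazenyl-3-(4-hydroxy-2-methoxyphenyl)-5-methoxy-6-(3-methylbut-2-en-1-yl)-3,4-dihydro-2H-chromen-7-yl 4-methylbenzenesulfonate (formed in situ; C3 arranged in space as in 16, formally 3S because C4 carries nitrogen; C4 either configuration) | COc1cc(O)ccc1[C@@H]1COc2cc(OS(=O)(=O)c3ccc(C)cc3)c(CC=C(C)C)c(OC)c2C1N=N | intermediate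
16 | (3R)-3-(4-hydroxy-2-methoxyphenyl)-5-methoxy-6-(3-methylbut-2-en-1-yl)-3,4-dihydro-2H-chromen-7-yl 4-methylbenzenesulfonate | COc1cc(O)ccc1[C@@H]1COc2cc(OS(=O)(=O)c3ccc(C)cc3)c(CC=C(C)C)c(OC)c2C1 | intermediate
17 | (3R)-3-(4-hydroxy-2-methoxyphenyl)-5-methoxy-6-(3-methylbut-2-en-1-yl)-3,4-dihydro-2H-chromen-7-ol | COc1cc(O)ccc1[C@@H]1COc2cc(O)c(CC=C(C)C)c(OC)c2C1 | target

**Step count and risks**

Total step count: 10.
Longest linear sequence: 7 steps (steps 1, 2, 3, 7, 8, 9, 10 from compound 1; the ring B branch through steps 4, 5, 6 is equally long).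

The three steps most likely to fail:

Step 9 (the proposed new method). What may go wrong: closure through the terminal nitrogen of the hydrazone or through ring carbon C8 instead of C4; tautomerisation of the diazene to a C4 hydrazone in place of N2 loss; intermolecular trapping of the quinone methide; or insufficient facial selectivity at C3. The fallback uses known chemistry, keeps the C3–C4 ring closure and moves the stereochemical event to a separate step. It sets out from 12: Dess–Martin periodinane (NaHCO3, CH2Cl2, 0 °C) should oxidise the secondary alcohol to the keto aldehyde F1. An intramolecular McMurry coupling of the aldehyde and ketone carbons (TiCl4, Zn, pyridine, THF, reflux) should then close ring C as the C3=C4 alkene, the 2H-chromene pivalate F2. K2CO3 in MeOH at rt should remove the pivalate to give the 4'-phenol F3. F3 would then be reduced by phosphoric-acid-catalysed transfer hydrogenation (TRIP, Hantzsch ester, CH2Cl2, 35 °C), in which protonation at C4 gives the cyclic para-quinone methide and hydride is delivered to one face of C3 while the prenyl alkene is not touched. This comes back to the route at 16.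

Step 7. What may go wrong: opening of the epoxide at the benzylic carbon, which gives the regioisomeric ether, and transfer of the pivaloyl group to a phenoxide at 65 °C. The fallback removes the epoxide from the pathway. It sets out from 10 and 6: silylation of 10 (TBSCl, imidazole, DMF, rt) should give the silyl ether F4, which cannot close to an epoxide. SN2 etherification of F4 with phenol 6 (Cs2CO3, NaI cat., DMF, 60 °C) can then place O1 only on the CH2 carbon and should give the silyl ether F5. Bu4NF buffered with AcOH (THF, 0 °C) should free the alcohol, and the fallback comes back to the route at 12.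

Step 8. What may go wrong: condensation of two aldehyde molecules with one hydrazine to the azine, reduction of the prenyl double bond by diimide if air enters, and slow hydrazinolysis of the hindered ester that forces higher temperature. The fallback delivers the N–H hydrazone by exchange instead of direct condensation. It sets out from 12: condensation with 1,1-dimethylhydrazine (EtOH, AcOH cat., rt) should give the N,N-dimethylhydrazone F6, which cannot form an azine. Treatment of F6 with a large excess of anhydrous hydrazine (EtOH, 50 °C, Ar) should exchange the hydrazone nitrogen and cleave the pivalate in the same pot, and the fallback comes back to the route at 13.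

Further compounds
F1 | step 9 | 4-{[2-formyl-3-methoxy-4-(3-methylbut-2-en-1-yl)-5-(tosyloxy)phenoxy]acetyl}-3-methoxyphenyl 2,2-dimethylpropanoate | COc1cc(OC(=O)C(C)(C)C)ccc1C(=O)COc1cc(OS(=O)(=O)c2ccc(C)cc2)c(CC=C(C)C)c(OC)c1C=O
F2 | step 9 | 3-methoxy-4-[5-methoxy-6-(3-methylbut-2-en-1-yl)-7-(tosyloxy)-2H-chromen-3-yl]phenyl 2,2-dimethylpropanoate | COc1cc(OC(=O)C(C)(C)C)ccc1C1=Cc2c(OC)c(CC=C(C)C)c(OS(=O)(=O)c3ccc(C)cc3)cc2OC1
F3 | step 9 | 3-(4-hydroxy-2-methoxyphenyl)-5-methoxy-6-(3-methylbut-2-en-1-yl)-2H-chromen-7-yl 4-methylbenzenesulfonate | COc1cc(O)ccc1C1=Cc2c(OC)c(CC=C(C)C)c(OS(=O)(=O)c3ccc(C)cc3)cc2OC1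
F4 | step 7 | 4-{2-bromo-1-[(tert-butyldimethylsilyl)oxy]ethyl}-3-methoxyphenyl 2,2-dimethylpropanoate (racemic) | COc1cc(OC(=O)C(C)(C)C)ccc1C(CBr)O[Si](C)(C)C(C)(C)C
F5 | step 7 | 4-{1-[(tert-butyldimethylsilyl)oxy]-2-[2-formyl-3-methoxy-4-(3-methylbut-2-en-1-yl)-5-(tosyloxy)phenoxy]ethyl}-3-methoxyphenyl 2,2-dimethylpropanoate (racemic) | COc1cc(OC(=O)C(C)(C)C)ccc1C(COc1cc(OS(=O)(=O)c2ccc(C)cc2)c(CC=C(C)C)c(OC)c1C=O)O[Si](C)(C)C(C)(C)C
F6 | step 8 | 4-{2-[2-[(E)-(2,2-dimethylhydrazinylidene)methyl]-3-methoxy-4-(3-methylbut-2-en-1-yl)-5-(tosyloxy)phenoxy]-1-hydroxyethyl}-3-methoxyphenyl 2,2-dimethylpropanoate (racemic) | COc1cc(OC(=O)C(C)(C)C)ccc1C(O)COc1cc(OS(=O)(=O)c2ccc(C)cc2)c(CC=C(C)C)c(OC)c1/C=N/N(C)C
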